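The isoflavone is opened at the C2=C3 enol-ether double bond of ring C, which lies between O1 and C3, the carbon that carries ring B; both of its carbons can be terminal alkene carbons. One ring-closing metathesis with expulsion of ethene therefore forms C2=C3 and ring C together, giving a 3-aryl-4H-chromen-4-ol whose C4 carbinol is then oxidised to the chromone carbonyl. The metathesis substrate is a ring A aryl vinyl ether (O1–CH=CH2) with an ortho CH(OH)–C(=CH2)–aryl arm. It is assembled from a dibenzylated O-vinyl salicylaldehyde and a 1-arylvinyllithium made by a Shapiro reaction.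

Key step: step 9

Remark: carbinols 13 and 14 are taken to be acid-labile (ring A stabilises a benzylic cation, and 14 is the pseudobase of a benzopyrylium ion), so both are worked up without acid, 13 is purified on Et3N-deactivated silica, and 14 is carried crude into step 10; their carbinol carbon is racemic and ends as the C4 carbonyl.

Step 1
Reactants: 1 3,5-dihydroxy-4-methoxybenzoic acid
Product: 2 benzyl 3,5-bis(benzyloxy)-4-methoxybenzoate
Conditions: BnBr (3.3 equiv), K2CO3 (4 equiv), DMF, 60 °C
Reagents that add atoms: benzyl bromide, BrCc1ccccc1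
Why: Williamson etherification of both phenols and SN2 alkylation of the carboxylate by benzyl bromide under carbonate base should cap all three acidic sites in one operation.

Step 2
Reactants: 2 benzyl 3,5-bis(benzyloxy)-4-methoxybenzoate
Product: 3 [3,5-bis(benzyloxy)-4-methoxyphenyl]methanol
Conditions: LiAlH4, THF, 0 °C to rt; then H2O, aq. NaOH (Fieser work-up)
Reagents that add atoms: none
Why: Hydride reduction of the ester by LiAlH4 should give the primary benzylic alcohol while aryl benzyl and methyl ethers are inert to the reagent.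

Step 3
Reactants: 3 [3,5-bis(benzyloxy)-4-methoxyphenyl]methanol
Product: 4 3,5-bis(benzyloxy)-4-methoxybenzaldehyde
Conditions: MnO2 (activated, excess), CH2Cl2, rt
Reagents that add atoms: none
Why: Activated MnO2 oxidises benzylic alcohols selectively to aldehydes without over-oxidation and without touching the ethers.

Step 4
Reactants: 4 3,5-bis(benzyloxy)-4-methoxybenzaldehyde
Product: 6 3,5-bis(benzyloxy)-4-methoxyphenol, via aryl formate 5 (not isolated)
Conditions: mCPBA, CH2Cl2, 0 °C to rt; aq. NaHCO3 wash; then K2CO3 (cat.), MeOH, rt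
Reagents that add atoms: mCPBA (3-chloroperoxybenzoic acid), O=C(OO)c1cccc(Cl)c1
Why: Baeyer–Villiger (Dakin-type) oxidation of an electron-rich benzaldehyde proceeds with migration of the trialkoxyaryl group to the aryl formate, which mild methanolysis should cleave to the phenol.

Step 5
Reactants: 6 3,5-bis(benzyloxy)-4-methoxyphenol
Product: 7 2,4-bis(benzyloxy)-6-hydroxy-3-methoxybenzaldehyde
Conditions: MgCl2, Et3N, (CH2O)n, MeCN, reflux; dilute HCl work-up
Reagents that add atoms: paraformaldehyde (formaldehyde), C=O
Why: Casnati–Skattebøl ortho-formylation, in which the magnesium phenoxide delivers formaldehyde only to the ortho carbon (both ortho positions of 6 are equivalent by symmetry) and a second formaldehyde accepts the hydride, should give the salicylaldehyde as a single regioisomer.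

Step 6
Reactants: 7 2,4-bis(benzyloxy)-6-hydroxy-3-methoxybenzaldehyde; 8 vinyl acetate
Product: 9 2,4-bis(benzyloxy)-6-(ethenyloxy)-3-methoxybenzaldehyde
Conditions: [Ir(cod)Cl]2 (2 mol%), Na2CO3 (0.6 equiv), vinyl acetate (3 equiv), toluene, 100 °C
Reagents that add atoms: none
Why: Iridium-catalysed transfer vinylation of a phenol from vinyl acetate (addition of the phenoxide to the coordinated vinyl ester, then loss of acetate) runs under weakly basic conditions that the aldehyde and the benzyl ethers should tolerate.

Step 7
Reactants: 10 1-(3,4,5-trimethoxyphenyl)ethanone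
Product: 11 (E)-N'-[1-(3,4,5-trimethoxyphenyl)ethylidene]-2,4,6-tri(propan-2-yl)benzenesulfonohydrazide
Conditions: 2,4,6-triisopropylbenzenesulfonohydrazide, MeOH, HCl (cat.), rt
Reagents that add atoms: 2,4,6-tri(propan-2-yl)benzenesulfonohydrazide, CC(C)c1cc(C(C)C)c(S(=O)(=O)NN)c(C(C)C)c1
Why: Acid-catalysed condensation of the methyl ketone with the sulfonyl hydrazide should give the crystalline hydrazone, with the sulfonamide nitrogen anti to the larger aryl group (E).

Step 8
Reactants: 11 (E)-N'-[1-(3,4,5-trimethoxyphenyl)ethylidene]-2,4,6-tri(propan-2-yl)benzenesulfonohydrazide; 9 2,4-bis(benzyloxy)-6-(ethenyloxy)-3-methoxybenzaldehyde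
Product: 13 1-[2,4-bis(benzyloxy)-6-(ethenyloxy)-3-methoxyphenyl]-2-(3,4,5-trimethoxyphenyl)prop-2-en-1-ol (racemic), via 1-arylvinyllithium 12 (not isolated)
Conditions: 11 (1.3 equiv), n-BuLi (2.1 equiv per 11), THF, −78 to 0 °C; then 9, THF, −78 to −20 °C; aq. NaHCO3 quench
Reagents that add atoms: none
Why: Shapiro reaction, in which double deprotonation of the hydrazone and loss of sulfinate and N2 give vinyllithium 12, followed by 1,2-addition to the aldehyde of 9; the carbinol stereocentre forms as a racemate, which is harmless because it becomes the C4 carbonyl in step 10.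

Step 9
Reactants: 13 1-[2,4-bis(benzyloxy)-6-(ethenyloxy)-3-methoxyphenyl]-2-(3,4,5-trimethoxyphenyl)prop-2-en-1-ol (racemic)
Product: 14 5,7-bis(benzyloxy)-6-methoxy-3-(3,4,5-trimethoxyphenyl)-4H-chromen-4-ol (racemic)
Conditions: second-generation Grubbs catalyst RuCl2(=CHPh)(H2IMes)(PCy3) (10 mol%, two portions), 1,4-benzoquinone (10 mol%), degassed toluene (0.005 M), 80 °C, argon sparge; filtration through basic alumina
Reagents that add atoms: none
Why: The catalyst loads onto the monosubstituted vinyl ether of 13 to give an aryloxy-substituted ruthenium carbene, which adds across the neighbouring 1,1-disubstituted styrene alkene to a metallacyclobutane and collapses to the C2=C3 bond, releasing Ru=CH2 and, on turnover, ethene. The closest known reaction type is enol ether–olefin ring-closing metathesis of aryl vinyl ethers carrying an ortho alkenyl chain, which gives 4H-chromenes and benzofurans with the same catalyst. Ring C is closed as a six-membered ring by forming an endocyclic trisubstituted enol-ether alkene, the tether O1–C8a–C4a–C4 being held cis by ring A. No stereocentre is created; the racemic C4 carbinol is carried through unchanged and erased in step 10. The step needs chemoselectivity for ring closure over parking of ruthenium as the heteroatom-stabilised carbene, over intermolecular metathesis and over ruthenium hydride isomerisation of the allylic alcohol; the rigid ortho tether, high dilution with removal of ethene, the free allylic hydroxyl beside the hindered alkene and the benzoquinone additive should secure this. The new alkene is trisubstituted and conjugated with ring B and O1, so it should not re-enter the catalytic cycle.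

Step 10
Reactants: 14 5,7-bis(benzyloxy)-6-methoxy-3-(3,4,5-trimethoxyphenyl)-4H-chromen-4-ol (racemic)
Product: 15 5,7-bis(benzyloxy)-6-methoxy-3-(3,4,5-trimethoxyphenyl)-4H-chromen-4-one
Conditions: crude 14, MnO2 (activated, 15 equiv), CH2Cl2, rt
Reagents that add atoms: none
Why: MnO2 oxidation of the allylic and benzylic C4 carbinol should give the vinylogous ester carbonyl of the chromone, removing both the stereocentre and the acid lability of 14.

Step 11
Reactants: 15 5,7-bis(benzyloxy)-6-methoxy-3-(3,4,5-trimethoxyphenyl)-4H-chromen-4-one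
Product: 16 5,7-dihydroxy-6-methoxy-3-(3,4,5-trimethoxyphenyl)-4H-chromen-4-one
Conditions: H2 (1 atm), 10% Pd/C, EtOAc–MeOH, rt, stopped after uptake of 2 equiv H2
Reagents that add atoms: none
Why: Palladium-catalysed hydrogenolysis cleaves both aryl benzyl ethers, whereas the aryl methyl ethers are inert and the conjugated trisubstituted C2=C3 bond of the chromone is reduced much more slowly.

Compound list
1 | 3,5-dihydroxy-4-methoxybenzoic acid | COc1c(O)cc(C(=O)O)cc1O | starting material
2 | benzyl 3,5-bis(benzyloxy)-4-methoxybenzoate | COc1c(OCc2ccccc2)cc(C(=O)OCc2ccccc2)cc1OCc1ccccc1 | intermediate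
3 | [3,5-bis(benzyloxy)-4-methoxyphenyl]methanol | COc1c(OCc2ccccc2)cc(CO)cc1OCc1ccccc1 | intermediate
4 | 3,5-bis(benzyloxy)-4-methoxybenzaldehyde | COc1c(OCc2ccccc2)cc(C=O)cc1OCc1ccccc1 | intermediate
5 | 3,5-bis(benzyloxy)-4-methoxyphenyl formate (not isolated) | COc1c(OCc2ccccc2)cc(OC=O)cc1OCc1ccccc1 | intermediate
6 | 3,5-bis(benzyloxy)-4-methoxyphenol | COc1c(OCc2ccccc2)cc(O)cc1OCc1ccccc1 | intermediate
7 | 2,4-bis(benzyloxy)-6-hydroxy-3-methoxybenzaldehyde | COc1c(OCc2ccccc2)cc(O)c(C=O)c1OCc1ccccc1 | intermediate
8 | vinyl acetate (ethenyl acetate) | C=COC(C)=O | starting material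
9 | 2,4-bis(benzyloxy)-6-(ethenyloxy)-3-methoxybenzaldehyde | COc1c(OCc2ccccc2)cc(OC=C)c(C=O)c1OCc1ccccc1 | intermediate
10 | 1-(3,4,5-trimethoxyphenyl)ethanone | CC(=O)c1cc(OC)c(OC)c(OC)c1 | starting material
11 | (E)-N'-[1-(3,4,5-trimethoxyphenyl)ethylidene]-2,4,6-tri(propan-2-yl)benzenesulfonohydrazide | C/C(=N\NS(=O)(=O)c1c(C(C)C)cc(C(C)C)cc1C(C)C)c1cc(OC)c(OC)c(OC)c1 | intermediate
12 | [1-(3,4,5-trimethoxyphenyl)ethenyl]lithium (not isolated) | [Li]C(=C)c1cc(OC)c(OC)c(OC)c1 | intermediate
13 | 1-[2,4-bis(benzyloxy)-6-(ethenyloxy)-3-methoxyphenyl]-2-(3,4,5-trimethoxyphenyl)prop-2-en-1-ol (racemic) | C=COc1cc(OCc2ccccc2)c(OC)c(OCc2ccccc2)c1C(O)C(=C)c1cc(OC)c(OC)c(OC)c1 | intermediate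
14 | 5,7-bis(benzyloxy)-6-methoxy-3-(3,4,5-trimethoxyphenyl)-4H-chromen-4-ol (racemic) | OC1C(c2cc(OC)c(OC)c(OC)c2)=COc2cc(OCc3ccccc3)c(OC)c(OCc3ccccc3)c21 | intermediate
15 | 5,7-bis(benzyloxy)-6-methoxy-3-(3,4,5-trimethoxyphenyl)-4H-chromen-4-one | O=c1c(-c2cc(OC)c(OC)c(OC)c2)coc2cc(OCc3ccccc3)c(OC)c(OCc3ccccc3)c12 | intermediate
16 | 5,7-dihydroxy-6-methoxy-3-(3,4,5-trimethoxyphenyl)-4H-chromen-4-one | COc1cc(-c2coc3cc(O)c(OC)c(O)c3c2=O)cc(OC)c1OC | target

Total step count: 11
Longest linear sequence: 10 steps (steps 1–6 and 8–11, from 1 to 16); step 7 is the one-step side branch from 10.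

Steps most likely to fail

Step 9. Ruthenium may stay parked as the aryloxycarbene and decay to hydride species, which would stall turnover and isomerise the allylic alcohol to a saturated ketone, or the C4 carbinol may ionise on heating. The fallback sets out from 13 and closes ring C at O1–C2 instead. Oxidation of 13 with Dess–Martin periodinane and NaHCO3 in CH2Cl2 should give the aryl vinyl ketone F1. Dilute HCl in THF at 40 °C hydrolyses the vinyl ether to the free phenol F2. On buffering with NaOAc in EtOH, F2 closes by 6-endo oxa-Michael addition to the racemic isoflavanone F3. Dehydrogenation of F3 with DDQ in refluxing 1,4-dioxane comes back to the route at 15.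

Step 6. The phenol is tied to the ortho formyl group by a hydrogen bond, so transfer vinylation may be slow and O-acetylation may compete. The fallback sets out from 7 and builds the vinyl group by alkylation and elimination. Alkylation with excess 1,2-dibromoethane and K2CO3 in DMF at 60 °C should give the 2-bromoethyl ether F4. E2 dehydrobromination of F4 with KOtBu in THF at 0 °C comes back to the route at 9.

Step 8. The vinyllithium may be quenched by solvent before it meets the hindered aldehyde, and the new hydroxyl may ionise or add to the vinyl ether during work-up. The fallback sets out from 10 and 9 and replaces the organolithium by a chromium reagent under neutral conditions. Enolisation of 10 with KN(SiMe3)2 and trapping with PhNTf2 in THF at −78 °C should give the enol triflate F5. Nozaki–Hiyama–Kishi coupling of F5 with 9 (CrCl2 in excess, NiCl2 catalytic, DMF, rt) comes back to the route at 13.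

Further compounds
F1 | step 9 | 1-[2,4-bis(benzyloxy)-6-(ethenyloxy)-3-methoxyphenyl]-2-(3,4,5-trimethoxyphenyl)prop-2-en-1-one | C=COc1cc(OCc2ccccc2)c(OC)c(OCc2ccccc2)c1C(=O)C(=C)c1cc(OC)c(OC)c(OC)c1
F2 | step 9 | 1-[2,4-bis(benzyloxy)-6-hydroxy-3-methoxyphenyl]-2-(3,4,5-trimethoxyphenyl)prop-2-en-1-one | Oc1cc(OCc2ccccc2)c(OC)c(OCc2ccccc2)c1C(=O)C(=C)c1cc(OC)c(OC)c(OC)c1
F3 | step 9 | 5,7-bis(benzyloxy)-6-methoxy-3-(3,4,5-trimethoxyphenyl)-2,3-dihydro-4H-chromen-4-one (racemic) | O=C1C(c2cc(OC)c(OC)c(OC)c2)COc2cc(OCc3ccccc3)c(OC)c(OCc3ccccc3)c21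
F4 | step 6 | 2,4-bis(benzyloxy)-6-(2-bromoethoxy)-3-methoxybenzaldehyde | COc1c(OCc2ccccc2)cc(OCCBr)c(C=O)c1OCc1ccccc1
F5 | step 8 | 1-(3,4,5-trimethoxyphenyl)ethenyl trifluoromethanesulfonate | C=C(OS(=O)(=O)C(F)(F)F)c1cc(OC)c(OC)c(OC)c1
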